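**Retrosynthetic overview**

1. The free (E)-4-hydroxystyryl arm is cut as a Heck bond, so the terminal resveratrol unit is replaced by 5-iodoresorcinol; its iodine shields the two carbons next to it and leaves the carbon between the two hydroxyls for coupling.
2. Key disconnection, used twice: each trans-2,3-diaryl-2,3-dihydrobenzofuran is opened along the biosynthetic oxidative stilbene–resorcinol [3+2] (stilbene C8 to the carbon between the two resorcinol OH groups, then phenol closure on the p-quinone methide). Both couplings run under one chiral phosphoric acid, so both R,R pairs come from the same catalyst antipode.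
3. Ring order: first dihydrobenzofuran from resveratrol (1) + 5-iodoresorcinol (2) → 4; second dihydrobenzofuran from oxyresveratrol (5) onto the free resorcinol ring of 4 → 7; then Heck with 4-acetoxystyrene (8) → 10.

Assumption: the sense of induction of the phosphoric acid cannot be predicted with certainty; the route is written for the TRIP antipode that gives the (2R,3R) ring (assigned on 4 by anomalous dispersion of iodine).

**Step 1**
Reactants: 1 trans-resveratrol; 2 5-iodoresorcinol (5 equiv, excess recovered)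
Product: 4 (2R,3R)-3-(3,5-dihydroxyphenyl)-2-(4-hydroxyphenyl)-6-iodo-2,3-dihydro-1-benzofuran-4-ol, via p-quinone methide 3 (not isolated)
Conditions: PhIO (1.05 equiv), TRIP (10 mol %, antipode chosen for the 2R,3R ring), 4 Å MS, EtOAc/CH2Cl2 1:1, −30 °C, 1 added over 4 h
Reagents that add atoms: none
Why: Proposed new method: an enantioselective version of the biosynthetic oxidative phenol coupling/oxa-Michael [3+2]; acid-activated PhIO takes two electrons from the 4-hydroxystilbene, the C8-electrophilic oxidised stilbene stays paired with the chiral phosphate (which also hydrogen-bonds a resorcinol OH), and Friedel–Crafts attack by C2 of 2 (para to iodine, not flanked by it) sets C3 as R; rearomatisation gives p-quinone methide 3, whose acid-catalysed 5-exo oxa-1,6-addition closes the trans ring (C2 R, also the thermodynamic isomer); closest known reactions are the PhI(OAc)2- and FeCl3-mediated biomimetic couplings of 4-hydroxystilbenes and propenylphenols to 2,3-dihydrobenzofurans and phosphoric-acid-catalysed enantioselective Friedel–Crafts and remote 1,6/1,8-additions to p-quinone methides.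

**Step 2**
Reactants: 5 trans-oxyresveratrol; 4 (2 equiv, excess recovered)
Product: 7 (2R,3R)-3-[(2R,3R)-2-(2,4-dihydroxyphenyl)-3-(3,5-dihydroxyphenyl)-4-hydroxy-2,3-dihydro-1-benzofuran-6-yl]-2-(4-hydroxyphenyl)-6-iodo-2,3-dihydro-1-benzofuran-4-ol, via p-quinone methide 6 (not isolated)
Conditions: PhIO (1.05 equiv based on 5), TRIP (15 mol %, antipode chosen for the new 2R,3R ring), 4 Å MS, EtOAc/CH2Cl2 1:1, −30 °C, 5 added over 6 h
Reagents that add atoms: none
Why: Proposed new method: the same catalytic oxidative Friedel–Crafts/oxa-Michael [3+2] as in step 1; only the stilbene 5 is oxidised (4 has no stilbene), and the free 3,5-dihydroxyphenyl ring of 4 attacks between its two OH groups because both positions next to the bulky C3 substituent are shielded (as 5-tert-alkylresorcinols do in cannabinoid syntheses); the existing ring is too remote to bias the new one, so the same acid antipode, with the 2-OH of 5 as an extra hydrogen-bond anchor, sets the new C3 as R and closure of p-quinone methide 6 gives the trans ring (new C2 R); closest known reactions as in step 1.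

**Step 3**
Reactants: 7 iodide from step 2; 8 4-acetoxystyrene (1.5 equiv)
Product: 10 (2R,3R)-3-[(2R,3R)-2-(2,4-dihydroxyphenyl)-3-(3,5-dihydroxyphenyl)-4-hydroxy-2,3-dihydro-1-benzofuran-6-yl]-2-(4-hydroxyphenyl)-6-[(E)-2-(4-hydroxyphenyl)ethenyl]-2,3-dihydro-1-benzofuran-4-ol, via aryl acetate 9 (not isolated)
Conditions: Pd(OAc)2 (5 mol %), n-Bu4NCl, NaHCO3, DMF, 70 °C, Ar; then NH3 (7 M in MeOH), rt
Reagents that add atoms: none
Why: Mizoroki–Heck reaction (Jeffery conditions) of the aryl iodide with the styrene gives the E-stilbene, and ammonolysis removes the acetate (and any migrated acetyl); bicarbonate and ammonia are too weak to open the dihydrobenzofurans, so no stereocentre is touched.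

**Compound list**

1 | trans-resveratrol | Oc1ccc(/C=C/c2cc(O)cc(O)c2)cc1 | starting material
2 | 5-iodoresorcinol (5-iodobenzene-1,3-diol) | Oc1cc(O)cc(I)c1 | starting material
3 | 4-[(2R)-2-(2,6-dihydroxy-4-iodophenyl)-2-(3,5-dihydroxyphenyl)ethylidene]cyclohexa-2,5-dien-1-one | O=C1C=CC(=C[C@@H](c2c(O)cc(I)cc2O)c2cc(O)cc(O)c2)C=C1 | intermediate
4 | (2R,3R)-3-(3,5-dihydroxyphenyl)-2-(4-hydroxyphenyl)-6-iodo-2,3-dihydro-1-benzofuran-4-ol (trans) | Ic1cc(O)c2c(c1)O[C@@H](c1ccc(O)cc1)[C@@H]2c1cc(O)cc(O)c1 | intermediate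
5 | trans-oxyresveratrol | Oc1ccc(/C=C/c2cc(O)cc(O)c2)c(O)c1 | starting material
6 | 4-{(2R)-2-[2,6-dihydroxy-4-((2R,3R)-4-hydroxy-2-(4-hydroxyphenyl)-6-iodo-2,3-dihydro-1-benzofuran-3-yl)phenyl]-2-(3,5-dihydroxyphenyl)ethylidene}-3-hydroxycyclohexa-2,5-dien-1-one (alkene geometry not defined) | Ic1cc(O)c2c(c1)O[C@@H](c1ccc(O)cc1)[C@@H]2c1cc(O)c(c(O)c1)[C@H](C=C1C=CC(=O)C=C1O)c1cc(O)cc(O)c1 | intermediate
7 | (2R,3R)-3-[(2R,3R)-2-(2,4-dihydroxyphenyl)-3-(3,5-dihydroxyphenyl)-4-hydroxy-2,3-dihydro-1-benzofuran-6-yl]-2-(4-hydroxyphenyl)-6-iodo-2,3-dihydro-1-benzofuran-4-ol | Ic1cc(O)c2c(c1)O[C@@H](c1ccc(O)cc1)[C@@H]2c1cc(O)c2c(c1)O[C@@H](c1ccc(O)cc1O)[C@@H]2c1cc(O)cc(O)c1 | intermediate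
8 | 4-acetoxystyrene | CC(=O)Oc1ccc(C=C)cc1 | starting material
9 | 4-[(E)-2-{(2R,3R)-3-[(2R,3R)-2-(2,4-dihydroxyphenyl)-3-(3,5-dihydroxyphenyl)-4-hydroxy-2,3-dihydro-1-benzofuran-6-yl]-4-hydroxy-2-(4-hydroxyphenyl)-2,3-dihydro-1-benzofuran-6-yl}ethenyl]phenyl acetate | CC(=O)Oc1ccc(/C=C/c2cc(O)c3c(c2)O[C@@H](c2ccc(O)cc2)[C@@H]3c2cc(O)c3c(c2)O[C@@H](c2ccc(O)cc2O)[C@@H]3c2cc(O)cc(O)c2)cc1 | intermediate
10 | CNP0118407.2, (2R,3R)-3-[(2R,3R)-2-(2,4-dihydroxyphenyl)-3-(3,5-dihydroxyphenyl)-4-hydroxy-2,3-dihydro-1-benzofuran-6-yl]-2-(4-hydroxyphenyl)-6-[(E)-2-(4-hydroxyphenyl)ethenyl]-2,3-dihydro-1-benzofuran-4-ol | Oc1ccc(/C=C/c2cc(O)c3c(c2)O[C@@H](c2ccc(O)cc2)[C@@H]3c2cc(O)c3c(c2)O[C@@H](c2ccc(O)cc2O)[C@@H]3c2cc(O)cc(O)c2)cc1 | target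

**Step count and risks**

Total step count: 3. Longest linear sequence: 3 steps (1 → 4 → 7 → 10).

Steps most likely to fail, in order of risk:

Step 2. Three things can go wrong. Oxidised oxyresveratrol can close its own 2-OH onto C8 and end as a 2-arylbenzofuran. The nucleophile 4 is the hindered, valuable partner. The new ring is set relative to the old one only by the catalyst. The fallback reverses the ring order; it sets out from 5 and 2 and returns at 7. Compound 5 is oxidised under the step 1 conditions in the presence of a large excess (8 equiv) of cheap 2, so that bimolecular capture outruns the benzofuran closure. The quinone methide 4-[(2R)-2-(2,6-dihydroxy-4-iodophenyl)-2-(3,5-dihydroxyphenyl)ethylidene]-3-hydroxycyclohexa-2,5-dien-1-one F3 closes to (2R,3R)-2-(2,4-dihydroxyphenyl)-3-(3,5-dihydroxyphenyl)-6-iodo-2,3-dihydro-1-benzofuran-4-ol F4. Heck reaction of F4 with 8 as in step 3 gives 4-[(E)-2-{(2R,3R)-2-(2,4-dihydroxyphenyl)-3-(3,5-dihydroxyphenyl)-4-hydroxy-2,3-dihydro-1-benzofuran-6-yl}ethenyl]phenyl acetate F5 and, after ammonia, the stilbene dimer (2R,3R)-2-(2,4-dihydroxyphenyl)-3-(3,5-dihydroxyphenyl)-6-[(E)-2-(4-hydroxyphenyl)ethenyl]-2,3-dihydro-1-benzofuran-4-ol F6. F6 is then the oxidised partner (resveratrol type, no ortho-OH) in a second coupling with excess 2; the quinone methide 4-{(2R)-2-(2,6-dihydroxy-4-iodophenyl)-2-[(2R,3R)-2-(2,4-dihydroxyphenyl)-3-(3,5-dihydroxyphenyl)-4-hydroxy-2,3-dihydro-1-benzofuran-6-yl]ethylidene}cyclohexa-2,5-dien-1-one F7 closes to 7.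

Step 1. The level of induction of the new coupling is unproven, and 2 may attack next to iodine instead of between the hydroxyls. The fallback gives up catalyst control; it sets out from 1 and 2 and returns at 4. The coupling is run with FeCl3·6H2O in acetone at rt, the classical racemic stilbene C8–resorcinol coupling. The quinone methide then forms as 3 together with its mirror image 4-[(2S)-2-(2,6-dihydroxy-4-iodophenyl)-2-(3,5-dihydroxyphenyl)ethylidene]cyclohexa-2,5-dien-1-one F1, and closes to 4 together with its enantiomer (2S,3S)-3-(3,5-dihydroxyphenyl)-2-(4-hydroxyphenyl)-6-iodo-2,3-dihydro-1-benzofuran-4-ol F2. The racemate and any regioisomer are separated by preparative SFC on an amylose phase; F2 is discarded and 4 goes on to step 2.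

Step 3. A Heck reaction on an unprotected heptaphenol may stall or give base-induced side reactions. The fallback uses protection; it sets out from 7 and returns at 10. Ac2O/pyridine gives the heptaacetate of 7 F8. A classical Heck reaction of F8 with 8 (Pd(OAc)2, n-Bu4NCl, NaHCO3, DMF, 80 °C) gives the octaacetate of 10 F9. NH3 in MeOH at rt removes all eight acetates to give 10.

**Further compounds**

F1 | step 1 | 4-[(2S)-2-(2,6-dihydroxy-4-iodophenyl)-2-(3,5-dihydroxyphenyl)ethylidene]cyclohexa-2,5-dien-1-one | O=C1C=CC(=C[C@H](c2c(O)cc(I)cc2O)c2cc(O)cc(O)c2)C=C1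
F2 | step 1 | (2S,3S)-3-(3,5-dihydroxyphenyl)-2-(4-hydroxyphenyl)-6-iodo-2,3-dihydro-1-benzofuran-4-ol | Ic1cc(O)c2c(c1)O[C@H](c1ccc(O)cc1)[C@H]2c1cc(O)cc(O)c1
F3 | step 2 | 4-[(2R)-2-(2,6-dihydroxy-4-iodophenyl)-2-(3,5-dihydroxyphenyl)ethylidene]-3-hydroxycyclohexa-2,5-dien-1-one | O=C1C=CC(=C[C@@H](c2c(O)cc(I)cc2O)c2cc(O)cc(O)c2)C(O)=C1
F4 | step 2 | (2R,3R)-2-(2,4-dihydroxyphenyl)-3-(3,5-dihydroxyphenyl)-6-iodo-2,3-dihydro-1-benzofuran-4-ol | Ic1cc(O)c2c(c1)O[C@@H](c1ccc(O)cc1O)[C@@H]2c1cc(O)cc(O)c1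
F5 | step 2 | 4-[(E)-2-{(2R,3R)-2-(2,4-dihydroxyphenyl)-3-(3,5-dihydroxyphenyl)-4-hydroxy-2,3-dihydro-1-benzofuran-6-yl}ethenyl]phenyl acetate | CC(=O)Oc1ccc(/C=C/c2cc(O)c3c(c2)O[C@@H](c2ccc(O)cc2O)[C@@H]3c2cc(O)cc(O)c2)cc1
F6 | step 2 | (2R,3R)-2-(2,4-dihydroxyphenyl)-3-(3,5-dihydroxyphenyl)-6-[(E)-2-(4-hydroxyphenyl)ethenyl]-2,3-dihydro-1-benzofuran-4-ol | Oc1ccc(/C=C/c2cc(O)c3c(c2)O[C@@H](c2ccc(O)cc2O)[C@@H]3c2cc(O)cc(O)c2)cc1
F7 | step 2 | 4-{(2R)-2-(2,6-dihydroxy-4-iodophenyl)-2-[(2R,3R)-2-(2,4-dihydroxyphenyl)-3-(3,5-dihydroxyphenyl)-4-hydroxy-2,3-dihydro-1-benzofuran-6-yl]ethylidene}cyclohexa-2,5-dien-1-one | O=C1C=CC(=C[C@@H](c2c(O)cc(I)cc2O)c2cc(O)c3c(c2)O[C@@H](c2ccc(O)cc2O)[C@@H]3c2cc(O)cc(O)c2)C=C1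
F8 | step 3 | heptaacetate of 7 (all seven phenols acetylated, configuration unchanged) | Ic1cc(OC(C)=O)c2c(c1)O[C@@H](c1ccc(OC(C)=O)cc1)[C@@H]2c1cc(OC(C)=O)c2c(c1)O[C@@H](c1ccc(OC(C)=O)cc1OC(C)=O)[C@@H]2c1cc(OC(C)=O)cc(OC(C)=O)c1
F9 | step 3 | octaacetate of 10 (all eight phenols acetylated, configuration unchanged) | CC(=O)Oc1ccc(/C=C/c2cc(OC(C)=O)c3c(c2)O[C@@H](c2ccc(OC(C)=O)cc2)[C@@H]3c2cc(OC(C)=O)c3c(c2)O[C@@H](c2ccc(OC(C)=O)cc2OC(C)=O)[C@@H]3c2cc(OC(C)=O)cc(OC(C)=O)c2)cc1
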